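**Plan**

- Numbering: C1 (CO2H), C2, ring carbons C3 (on O2), C4, C5 (on O1), C6, C7 (CHMe), C8–C15, phenyl. The dioxolane carries both ring methyls on one face and the C2 and C6 methylenes on the other. C3–C4–C5 with its methyls is therefore acetylacetone plus H2O2, and the cis arms can be joined through C1 into a six-membered carbocycle (C1–C6), giving a meso 6,7-dioxabicyclo[3.2.1]octan-3-one.
- Retrosynthetic cuts, in order: the ester; C8–C9 (Wittig, then diimide); C6=C7 (Wittig, then reduction that sets C7); the C1–O–C6 lactone back to the C1–C6 bond of the meso ketone (Baeyer–Villiger); C2–C3 and C5–C6 together (double peroxycarbenium substitution, [3+3]); the dioxolane (diketone + H2O2).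
- Forward: the dioxolane ring first, then the temporary carbocycle across it, then oxidative opening of the carbocycle to the acetate arm and a C6 aldehyde, then the side chain by two olefinations.
- Stereochemistry: the cis relation at C3/C5 comes from the bridged ring; the absolute configuration at C3 and C5 from monooxygenase desymmetrisation of the meso ketone; C7 from an ene-reductase acting on the α-methyl enal.

Key step: step 4

Assumption: the enantiotopic preference of a Baeyer–Villiger monooxygenase cannot be predicted for this new ketone, so the enzyme of step 5 is taken to be the member of a cyclohexanone-/cyclopentanone-monooxygenase panel (types that are commonly enantiocomplementary on bridged ketones) that delivers the (1S,6R) lactone; the small peroxides of steps 1, 2 and 4 are handled in solution behind a shield.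

**Route**

Step 1
Reactants: 1 acetylacetone (pentane-2,4-dione); 2 hydrogen peroxide
Product: 3 3,5-dimethyl-1,2-dioxolane-3,5-diol (cis/trans mixture)
Conditions: 30% aq. H2O2 (1.0 equiv), Et2O, 0 °C → rt
Reagents that add atoms: none
Why: Double addition of hydrogen peroxide to the two carbonyl groups of the 1,3-diketone (cyclic bis-peroxyhemiketal formation) is favoured because the second addition closes a five-membered ring, and one equivalent of peroxide without strong acid should stop at the dioxolanediol instead of going on to bridged tetraoxanes.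

Step 2
Reactants: 3 3,5-dimethyl-1,2-dioxolane-3,5-diol
Product: 4 3,5-dimethoxy-3,5-dimethyl-1,2-dioxolane (cis/trans mixture)
Conditions: MeOH, (+)-camphor-10-sulfonic acid (5 mol%), 3 Å molecular sieves, 0 °C → rt; Et3N
Reagents that add atoms: methanol, CO
Why: Acid-catalysed ketalisation (hemiketal-to-ketal exchange through the peroxycarbenium ion) should replace both hydroxyls by methoxy while the five-membered peroxide ring is kept, and the cis/trans ratio is of no consequence because both centres are ionised in step 4.

Step 3
Reactants: 5 (trimethylsilyl)acetone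
Product: 7 2-(trimethylsilyloxy)allyltrimethylsilane, via lithium enolate 6 (not isolated)
Conditions: LiN(i-Pr)2, THF, −78 °C; Me3SiCl, −78 → 0 °C; distillation
Reagents that add atoms: chlorotrimethylsilane, C[Si](C)(C)Cl
Why: Kinetic deprotonation of an α-silyl ketone by a hindered lithium amide takes place at the methyl group remote from silicon, and O-silylation of that enolate (silyl enol ether formation) gives the allylsilane–enol silane hybrid that serves as an acetone 1,3-dianion equivalent.

Step 4
Reactants: 4 3,5-dimethoxy-3,5-dimethyl-1,2-dioxolane; 7 2-(trimethylsilyloxy)allyltrimethylsilane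
Product: 9 (1R,5S)-1,5-dimethyl-6,7-dioxabicyclo[3.2.1]octan-3-one (meso), via enol silane 8 (not isolated)
Conditions: Me3SiOTf (0.3 equiv), CH2Cl2 (0.01 M), −78 °C, 7 (1.0 equiv) added over 4 h, then → −30 °C; aq. NaHCO3
Reagents that add atoms: none
Why: Proposed new method: Me3SiOTf ionises one ketal of 4 to a peroxycarbenium ion that is captured at the CH2= terminus of 7, the developing cation being stabilised by the siloxy oxygen and the β-silicon, and loss of a silyl group (as Me3SiOMe, regenerating the silyl triflate) leaves enol silane 8 or its α-silyl ketone tautomer; ionisation of the second ketal then lets this tethered nucleophile attack the other ring carbon, so the C2–C3 and C5–C6 bonds form in turn. The closest known reaction types are the Lewis-acid substitution of 3-alkoxy-1,2-dioxolanes by enol silanes and allylsilanes and the [3+4] annulation of cyclic bis-acetals with bis-silyl enol ethers to oxygen-bridged ketones. The six-membered carbocycle (C2, C1, C6 across C3–C4–C5) closes in a 6-(enolendo)-exo-trig mode, the enol C=C lying inside the new ring and the C=O+ bond of the cation outside it. The two quaternary centres C3 and C5 are fixed relative to each other by the bridge itself, because three atoms can span the 3- and 5-positions of a five-membered ring only on one face, so both ketal isomers of 4 and both isomers of 8 converge on the one meso ketone with cis arms and cis methyls. What the step needs is closure in preference to a second intermolecular substitution or Hock-type migration in the cation, and this is secured by the three-atom tether that holds the enol silane over the cationic carbon, supported by slow addition of 7 to dilute 4 at −78 °C.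

Step 5
Reactants: 9 (1R,5S)-1,5-dimethyl-6,7-dioxabicyclo[3.2.1]octan-3-one
Product: 10 (1S,6R)-1,6-dimethyl-3,7,8-trioxabicyclo[4.2.1]nonan-4-one
Conditions: cyclohexanone monooxygenase (chosen from a panel), NADP+ (cat.), Na2HPO3, phosphite dehydrogenase, air, Tris·HCl buffer pH 7.5, 25 °C
Reagents that add atoms: dioxygen, O=O
Why: Enzymatic Baeyer–Villiger oxidation (addition of the flavin C4a-peroxide to the ketone and migration of one α-methylene) should desymmetrise the meso ketone because the chiral active site distinguishes the two enantiotopic CH2 groups, as it does in other bridged bicyclic ketones, and migration of the methylene on the (5S) bridgehead fixes both ring stereocentres absolutely while near-neutral buffer limits retro-Michael opening of the β-peroxy ketone.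

Step 6
Reactants: 10 (1S,6R)-1,6-dimethyl-3,7,8-trioxabicyclo[4.2.1]nonan-4-one
Product: 11 methyl 2-[(3R,5S)-5-(hydroxymethyl)-3,5-dimethyl-1,2-dioxolan-3-yl]acetate
Conditions: MeOH, (+)-camphor-10-sulfonic acid (10 mol%), rt; NaHCO3
Reagents that add atoms: methanol, CO
Why: Acid-catalysed transesterification (lactone methanolysis) should open the seven-membered lactone in excess methanol without touching the di-tertiary peroxide and without generating the ester enolate that a base would place next to the β-peroxide.

Step 7
Reactants: 11 methyl 2-[(3R,5S)-5-(hydroxymethyl)-3,5-dimethyl-1,2-dioxolan-3-yl]acetate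
Product: 12 methyl 2-[(3R,5S)-5-formyl-3,5-dimethyl-1,2-dioxolan-3-yl]acetate
Conditions: Dess–Martin periodinane, CH2Cl2, 0 °C → rt; used crude
Reagents that add atoms: none
Why: Dess–Martin oxidation converts the neopentyl-type primary alcohol to the aldehyde under metal-free conditions that dialkyl peroxides tolerate, and because the peroxide-bearing carbon next to the formyl group is quaternary the product can neither epimerise nor undergo Kornblum–DeLaMare cleavage.

Step 8
Reactants: 12 methyl 2-[(3R,5S)-5-formyl-3,5-dimethyl-1,2-dioxolan-3-yl]acetate; 13 2-(triphenylphosphoranylidene)propanal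
Product: 14 methyl 2-[(3R,5S)-3,5-dimethyl-5-[(1E)-2-methyl-3-oxoprop-1-en-1-yl]-1,2-dioxolan-3-yl]acetate
Conditions: toluene, 70 °C
Reagents that add atoms: none
Why: Wittig olefination with the formyl-stabilised ylide needs no added base and should give the (E)-trisubstituted enal, the α-peroxy substituent making the hindered aldehyde more electrophilic than a simple tertiary-alkyl aldehyde.

Step 9
Reactants: 14 methyl 2-[(3R,5S)-3,5-dimethyl-5-[(1E)-2-methyl-3-oxoprop-1-en-1-yl]-1,2-dioxolan-3-yl]acetate
Product: 15 methyl 2-[(3R,5R)-3,5-dimethyl-5-[(2S)-2-methyl-3-oxopropyl]-1,2-dioxolan-3-yl]acetate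
Conditions: ene-reductase (Old Yellow Enzyme 2 of Saccharomyces), NADP+ (cat.), Na2HPO3, phosphite dehydrogenase, phosphate buffer pH 7.0, t-BuOMe (10%), 25 °C; used at once
Reagents that add atoms: none
Why: Ene-reductase catalysis of the Old Yellow Enzyme type (flavin hydride to the β-carbon C6, anti protonation of the α-carbon C7 by the active-site tyrosine) is expected to turn the (E)-2-methyl-2-enal into the (S)-2-methylalkanal, so the catalyst and not the remote ring sets C7, and the neutral, metal-free aqueous medium should leave the O–O bond intact.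

Step 10
Reactants: 16 (7-bromoheptyl)benzene
Product: 17 triphenyl(7-phenylheptyl)phosphonium bromide
Conditions: PPh3, MeCN, reflux
Reagents that add atoms: triphenylphosphine, c1ccc(cc1)P(c1ccccc1)c1ccccc1
Why: SN2 quaternisation of triphenylphosphine by the unhindered primary bromide gives the phosphonium salt needed for the second Wittig reaction.

Step 11
Reactants: 15 methyl 2-[(3R,5R)-3,5-dimethyl-5-[(2S)-2-methyl-3-oxopropyl]-1,2-dioxolan-3-yl]acetate; 17 triphenyl(7-phenylheptyl)phosphonium bromide
Product: 19 methyl 2-[(3R,5R)-3,5-dimethyl-5-[(2S,3Z)-2-methyl-10-phenyldec-3-en-1-yl]-1,2-dioxolan-3-yl]acetate, via phosphonium ylide 18 (not isolated)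
Conditions: 17, NaN(SiMe3)2, THF, 0 °C; then 15, −78 → 0 °C
Reagents that add atoms: none
Why: Wittig olefination with the non-stabilised ylide should add to the aldehyde at −78 °C much faster than the ylide deprotonates C7 or the ester, so C8 is joined to C9 (mainly Z, which is irrelevant) without epimerising the α-stereocentre or triggering β-elimination of the peroxide.

Step 12
Reactants: 19 methyl 2-[(3R,5R)-3,5-dimethyl-5-[(2S,3Z)-2-methyl-10-phenyldec-3-en-1-yl]-1,2-dioxolan-3-yl]acetate
Product: 20 methyl 2-[(3R,5R)-3,5-dimethyl-5-[(2R)-2-methyl-10-phenyldecyl]-1,2-dioxolan-3-yl]acetate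
Conditions: KO2CN=NCO2K, AcOH, MeOH/CH2Cl2, 0 °C → rt
Reagents that add atoms: none
Why: Diimide reduction transfers two hydrogens to the disubstituted alkene through a concerted cyclic transition state and, unlike catalytic hydrogenation, should not cleave the O–O bond.

Step 13
Reactants: 20 methyl 2-[(3R,5R)-3,5-dimethyl-5-[(2R)-2-methyl-10-phenyldecyl]-1,2-dioxolan-3-yl]acetate
Product: 21 2-[(3R,5R)-3,5-dimethyl-5-[(2R)-2-methyl-10-phenyldecyl]-1,2-dioxolan-3-yl]acetic acid (target)
Conditions: LiOH, THF/H2O, 0 °C → rt; then 1 M HCl to pH 3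
Reagents that add atoms: lithium hydroxide (its oxygen ends in the carboxyl group), [Li+].[OH-]
Why: Saponification of the methyl ester (addition–elimination at the carbonyl) at low temperature should outrun enolate-triggered β-elimination of the peroxide, and acidification releases the free acid with all three stereocentres untouched.

**Compound list**

1 | acetylacetone (pentane-2,4-dione) | CC(=O)CC(C)=O | starting material
2 | hydrogen peroxide | OO | starting material
3 | 3,5-dimethyl-1,2-dioxolane-3,5-diol (cis/trans mixture) | CC1(O)CC(C)(O)OO1 | intermediate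
4 | 3,5-dimethoxy-3,5-dimethyl-1,2-dioxolane (cis/trans mixture) | COC1(C)CC(C)(OC)OO1 | intermediate
5 | (trimethylsilyl)acetone | CC(=O)C[Si](C)(C)C | starting material
6 | lithium 3-(trimethylsilyl)prop-1-en-2-olate | C=C(O[Li])C[Si](C)(C)C | intermediate
7 | 2-(trimethylsilyloxy)allyltrimethylsilane | C=C(C[Si](C)(C)C)O[Si](C)(C)C | intermediate
8 | 3-methoxy-3,5-dimethyl-5-[2-(trimethylsilyloxy)prop-2-en-1-yl]-1,2-dioxolane (both diastereomers) | COC1(C)CC(C)(CC(=C)O[Si](C)(C)C)OO1 | intermediate
9 | (1R,5S)-1,5-dimethyl-6,7-dioxabicyclo[3.2.1]octan-3-one (meso) | O=C1C[C@]2(C)C[C@](C)(C1)OO2 | intermediate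
10 | (1S,6R)-1,6-dimethyl-3,7,8-trioxabicyclo[4.2.1]nonan-4-one | O=C1OC[C@]2(C)C[C@](C)(C1)OO2 | intermediate
11 | methyl 2-[(3R,5S)-5-(hydroxymethyl)-3,5-dimethyl-1,2-dioxolan-3-yl]acetate | OC[C@]1(C)C[C@](C)(CC(=O)OC)OO1 | intermediate
12 | methyl 2-[(3R,5S)-5-formyl-3,5-dimethyl-1,2-dioxolan-3-yl]acetate | O=C[C@]1(C)C[C@](C)(CC(=O)OC)OO1 | intermediate
13 | 2-(triphenylphosphoranylidene)propanal | CC(C=O)=P(c1ccccc1)(c1ccccc1)c1ccccc1 | starting material
14 | methyl 2-[(3R,5S)-3,5-dimethyl-5-[(1E)-2-methyl-3-oxoprop-1-en-1-yl]-1,2-dioxolan-3-yl]acetate | O=C/C(C)=C/[C@]1(C)C[C@](C)(CC(=O)OC)OO1 | intermediate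
15 | methyl 2-[(3R,5R)-3,5-dimethyl-5-[(2S)-2-methyl-3-oxopropyl]-1,2-dioxolan-3-yl]acetate | C[C@H](C=O)C[C@]1(C)C[C@](C)(CC(=O)OC)OO1 | intermediate
16 | (7-bromoheptyl)benzene | BrCCCCCCCc1ccccc1 | starting material
17 | triphenyl(7-phenylheptyl)phosphonium bromide | [Br-].c1ccc(cc1)CCCCCCC[P+](c1ccccc1)(c1ccccc1)c1ccccc1 | intermediate
18 | triphenyl(7-phenylheptylidene)phosphorane | C(CCCCCCc1ccccc1)=P(c1ccccc1)(c1ccccc1)c1ccccc1 | intermediate
19 | methyl 2-[(3R,5R)-3,5-dimethyl-5-[(2S,3Z)-2-methyl-10-phenyldec-3-en-1-yl]-1,2-dioxolan-3-yl]acetate | C[C@H](/C=C\CCCCCCc1ccccc1)C[C@]1(C)C[C@](C)(CC(=O)OC)OO1 | intermediate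
20 | methyl 2-[(3R,5R)-3,5-dimethyl-5-[(2R)-2-methyl-10-phenyldecyl]-1,2-dioxolan-3-yl]acetate | C[C@H](CCCCCCCCc1ccccc1)C[C@]1(C)C[C@](C)(CC(=O)OC)OO1 | intermediate
21 | 2-[(3R,5R)-3,5-dimethyl-5-[(2R)-2-methyl-10-phenyldecyl]-1,2-dioxolan-3-yl]acetic acid | C[C@H](CCCCCCCCc1ccccc1)C[C@]1(C)C[C@](C)(CC(=O)O)OO1 | target

**Step count and risks**

Total: 13 steps. Longest linear sequence: 11 steps (1, 2, 4–9, 11–13); steps 3 and 10 prepare the two reagents.

Steps most likely to fail:

1. Step 4. The second peroxycarbenium ion may be captured intermolecularly (oligomers, bis-adducts), the cation may undergo Hock-type migration, or the enol silane may be protodesilylated before it can close. The two C–C bonds would then be made in separate operations of established type. Setting out from 4, substitution of one methoxy group by commercial 2-(trimethylsilyloxy)propene under Me3SiOTf in CH2Cl2 at −78 °C (the known enol-silane substitution of alkoxydioxolanes) should give the isolable methyl ketone 1-(5-methoxy-3,5-dimethyl-1,2-dioxolan-3-yl)propan-2-one F1. Treatment of F1 with Me3SiOTf and i-Pr2NEt in dilute CH2Cl2 (soft enolisation followed by Mukaiyama-type addition to the remaining ketal, a known one-flask sequence for ketones and dimethyl ketals) would pass through enol silane 8 and close the ring. Only the methyl-side enol silane can cyclise, since the internal one would have to form a four-membered ring. The route is rejoined at 9.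

2. Step 5. The enzyme may not accept a ketone flanked by two quaternary bridgeheads, may discriminate poorly between the enantiotopic methylenes, or the β-peroxy ketone may open by retro-Michael elimination and aromatise during long incubation in buffer. The oxidation would then be done chemically and the enantiomers separated. Setting out from 9, mCPBA with NaHCO3 in CH2Cl2 should give the racemic lactone rac-1,6-dimethyl-3,7,8-trioxabicyclo[4.2.1]nonan-4-one F2. Acid methanolysis as in step 6 would give the racemic hydroxy ester methyl 2-[(3R*,5S*)-5-(hydroxymethyl)-3,5-dimethyl-1,2-dioxolan-3-yl]acetate F3. Esterification with (S)-O-acetylmandelic acid (N,N'-dicyclohexylcarbodiimide, 4-(dimethylamino)pyridine) would give two diastereomeric esters to be separated by chromatography or crystallisation. The (3R,5S) diastereomer, methyl 2-[(3R,5S)-5-({[(2S)-2-acetoxy-2-phenylacetyl]oxy}methyl)-3,5-dimethyl-1,2-dioxolan-3-yl]acetate F4, would be methanolysed (K2CO3, MeOH, 0 °C) to rejoin the route at 11.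

3. Step 9. The ene-reductase may reject an enal with a tertiary-alkyl β-substituent, or the C7 configuration may erode by enolisation of the α-branched aldehyde in buffer. C7 would then be sorted out after a non-selective reduction. Setting out from 14, amine-salt-catalysed transfer hydrogenation (Hantzsch ester, dibenzylammonium trifluoroacetate, THF) should give 15 together with its C7 epimer methyl 2-[(3R,5R)-3,5-dimethyl-5-[(2R)-2-methyl-3-oxopropyl]-1,2-dioxolan-3-yl]acetate F5. NaBH4 in MeOH at 0 °C would reduce the mixture to the (2S) alcohol methyl 2-[(3R,5R)-5-[(2S)-3-hydroxy-2-methylpropyl]-3,5-dimethyl-1,2-dioxolan-3-yl]acetate F6 and the (2R) alcohol methyl 2-[(3R,5R)-5-[(2R)-3-hydroxy-2-methylpropyl]-3,5-dimethyl-1,2-dioxolan-3-yl]acetate F7. Lipase-catalysed acylation (Burkholderia cepacia lipase, vinyl acetate, t-BuOMe) discriminates 2-methyl-branched primary alcohols and is expected to acylate the (2S) epimer faster, giving the acetate methyl 2-[(3R,5R)-5-[(2S)-3-acetoxy-2-methylpropyl]-3,5-dimethyl-1,2-dioxolan-3-yl]acetate F8, separable from unreacted F7. Methanolysis (K2CO3, MeOH) back to F6 and Dess–Martin oxidation rejoin the route at 15.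

**Further compounds**

F1 | step 4 | 1-(5-methoxy-3,5-dimethyl-1,2-dioxolan-3-yl)propan-2-one (both diastereomers) | COC1(C)CC(C)(CC(C)=O)OO1
F2 | step 5 | rac-1,6-dimethyl-3,7,8-trioxabicyclo[4.2.1]nonan-4-one (both enantiomers) | O=C1OC[C@]2(C)C[C@](C)(C1)OO2.O=C1OC[C@@]2(C)C[C@@](C)(C1)OO2
F3 | step 5 | methyl 2-[(3R*,5S*)-5-(hydroxymethyl)-3,5-dimethyl-1,2-dioxolan-3-yl]acetate (racemate, both enantiomers) | OC[C@]1(C)C[C@](C)(CC(=O)OC)OO1.OC[C@@]1(C)C[C@@](C)(CC(=O)OC)OO1
F4 | step 5 | methyl 2-[(3R,5S)-5-({[(2S)-2-acetoxy-2-phenylacetyl]oxy}methyl)-3,5-dimethyl-1,2-dioxolan-3-yl]acetate | CC(=O)O[C@H](C(=O)OC[C@]1(C)C[C@](C)(CC(=O)OC)OO1)c1ccccc1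
F5 | step 9 | methyl 2-[(3R,5R)-3,5-dimethyl-5-[(2R)-2-methyl-3-oxopropyl]-1,2-dioxolan-3-yl]acetate | C[C@@H](C=O)C[C@]1(C)C[C@](C)(CC(=O)OC)OO1
F6 | step 9 | methyl 2-[(3R,5R)-5-[(2S)-3-hydroxy-2-methylpropyl]-3,5-dimethyl-1,2-dioxolan-3-yl]acetate | C[C@H](CO)C[C@]1(C)C[C@](C)(CC(=O)OC)OO1
F7 | step 9 | methyl 2-[(3R,5R)-5-[(2R)-3-hydroxy-2-methylpropyl]-3,5-dimethyl-1,2-dioxolan-3-yl]acetate | C[C@@H](CO)C[C@]1(C)C[C@](C)(CC(=O)OC)OO1
F8 | step 9 | methyl 2-[(3R,5R)-5-[(2S)-3-acetoxy-2-methylpropyl]-3,5-dimethyl-1,2-dioxolan-3-yl]acetate | C[C@H](COC(C)=O)C[C@]1(C)C[C@](C)(CC(=O)OC)OO1
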